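The summer run at 8.00 h holds 1.27 parts of target per part of side product. This partition ratio at a stated loading of second catalyst is a reading of the selectivity factor, and the new flasks are judged by it.

| flask | substrate | partner | free catalyst | second catalyst | remark | time |
|---|---|---|---|---|---|---|
| summer | 0.10 M | 1.1 equiv | 0.2 mol% | 0.78 mol% | run made earlier |  |
| spring | 0.10 M | 1.1 equiv | 0.2 mol% | 0.39 mol% | run made earlier |  |
| noon | 0.10 M | 1.1 equiv | 0.2 mol% | 1.6 mol% | run made earlier |  |
| dawn | 0.10 M | 1.1 equiv | 0.4 mol% | 0.78 mol% | run made earlier |  |
| north-east | 0.10 M (fed, over 8.0 h) | 1.10 equiv | 0.2 mol% | 0.78 mol% | all else is in the flask from the start; the feed brings no volume worth counting | 12 h |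
| south | 0.10 M | 1.10 equiv (fed, over 8.0 h) | 0.2 mol% | 0.78 mol% | all else is in the flask from the start; the feed brings no volume worth counting | 12 h |
| north-west | 0.10 M (in portions, 3, over 8.0 h) | 1.10 equiv | 0.2 mol% | 0.78 mol% | first portion at the start, last at 8.0 h | 12 h |
| west | 0.10 M | 1.10 equiv | 0.2 mol% | 0.78 mol% | everything together at the start | 12 h |

| run | time / h | target / % | side product / % |
|---|---|---|---|
| summer | 2.00 | 1.6 | 1.6 |
| summer | 4.00 | 4.7 | 3.7 |
| summer | 5.00 | 5.9 | 5.0 |
| summer | 8.00 | 12.7 | 10.0 |
| spring | 1.00 | 0.9 | 0.5 |
| spring | 2.50 | 0.8 | 1.8 |
| spring | 6.00 | 4.4 | 7.0 |
| spring | 15.0 | 16.0 | 25.6 |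
| noon | 4.00 | 7.2 | 3.5 |
| noon | 8.00 | 20.6 | 7.4 |
| noon | 10.0 | 24.9 | 9.6 |
| noon | 15.0 | 37.2 | 15.1 |
| dawn | 2.00 | 3.0 | 2.2 |
| dawn | 5.00 | 10.7 | 8.8 |
| dawn | 10.0 | 27.5 | 21.6 |
| dawn | 15.0 | 37.1 | 31.5 |

(readings scatter by 0.5 percentage points)

- the numbers in the tables scatter with a standard deviation of 0.5 percentage points

- the flask that comes out highest in share of target in target plus side product, or "all alike" when all lie within 1.5 percentage points (north-east / south / north-west / west / all alike)
- share of target in target plus side product at the end, north-east
- share of target in target plus side product at the end, south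
- share of target in target plus side product at the end, north-west
- share of target in target plus side product at the end, west

The earlier runs show what moves the ratio. At their last readings the spring run gives 0.625 with 0.39 mol% of second catalyst, and the noon run gives 2.46 with 1.6 mol%. So the ratio follows that loading. The dawn run, with twice the free catalyst, reads 1.18, so free catalyst leaves the ratio near its summer reading. Target and side product thus look like two exits from one pool. The earlier runs hold 0.10 M of substrate throughout the set, so they do not test its level. The new flasks carry 0.78 mol% of second catalyst, so the reckoning here gives each a share near 55.9%.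

A bench rule says that a slow feed starves the channel needing the fed species, which points to a lower share for south. The rule holds while the feed delivers less than the channel uses. By 2.00 h a steady feed has brought 0.275 equivalents of partner, whereas the summer run has made target from 1.6% of its substrate. That ratio is 17.2, so south lies beyond the border of the rule, and this reckoning puts south beside west.

The forecast differs. It gives 56.5% for north-east, 48% for south, 56% for north-west and 55% for west, and names north-east highest. On south it says: “Feeding partner starves early capture”.

The flasks end at 55.2% for north-east, 54.5% for south, 55.2% for north-west and 55.1% for west. The spread is less than the margin of 1.5 points, so the answer is all alike.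

    partner + catalyst intermediate → second catalyst + target (k = 67.0 /M/min)
    second catalyst + open intermediate ⇌ catalyst intermediate (K = 7.10 /M, k = 2.60 /M/min)
    substrate + free catalyst → free catalyst + open intermediate (k = 5.50 /M/min)
    partner ⇌ dormant form (K = 1.10, k = 0.00150 /min)
    open intermediate → side product (k = 0.00150 /min)

In north-west at 3.10 h, substrate passes into open intermediate with a half-life of 11 h, longer than the 5.7 h of open intermediate by its forward step into catalyst intermediate. Open intermediate in north-west still stands at 17.5% of the substrate charged at 12.0 h, made 1.15 times faster than used up. Target over side product in north-west is 1.23, beside the carried reading of 1.27. A neighbour flask, the same as north-west but with 0.31 mol% of second catalyst, takes the carried ratio scaled to 0.505, a share of 33.5%, and that neighbour gives 32.9%.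

(The earlier runs and the new flask were computed for substances that don't exist, noise included.)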